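**Plan**
Ring numbering used here is that of the cyclohex-2-en-1-one core: C1 (C=O), C2 (bears CH2OH), C3 (=CH), C4 (O-angeloyl), C5 (isopropyl), C6 (O-acyl).
Retrosynthesis: take off the two esters and the C2 hydroxymethyl (Morita–Baylis–Hillman), then the C2=C3 unsaturation (Saegusa–Ito), and trade the C5 isopropyl for a C5 ketone (olefination/hydrogenation).
Then cut C3–C4 and C1–C6 together. C4–C5–C6 with its two cis oxygens is dihydroxyacetone held in a 1,3-dioxan-5-one ring, and C3–C2–C1 is an acryloyl unit. What makes this possible is that both α-carbons of the latent C5 ketone carry the ring oxygens and the enone carbonyl sits 1,3 to C5.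
Forward: chiral enamine of 2,2-dimethyl-1,3-dioxan-5-one plus acryloyl chloride closes the carbocycle in one operation as a 2,4-dioxabicyclo[3.3.1]nonane-6,9-dione; then C9 isopropylidene, acetal opening, hydrogenation, enone, esters, hydroxymethyl.
Stereochemistry: C4 from the (2R,5R)-2,5-dimethylpyrrolidine auxiliary; C6 relayed in the same event because the three-carbon bridge can only span the two α-carbons cis; C5 by hydrogenation anti to both silyloxy groups; alkene geometries from angelic acid and an E-selective stabilised Wittig reaction.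

Key step: step 2

Remark: compounds 1, 2, 4, 8, 17, 20 and 21 are taken to be commercial; the sense of induction in step 2 rests on the steric model given there.

**Step 1**
Reactants: 1 2,2-dimethyl-1,3-dioxan-5-one; 2 (2R,5R)-2,5-dimethylpyrrolidine
Product: 3 (2R,5R)-1-(2,2-dimethyl-4H-1,3-dioxin-5-yl)-2,5-dimethylpyrrolidine
Conditions: 4 Å molecular sieves, toluene, 50 °C; filtered, concentrated, used crude
Reagents that add atoms: none
Why: Stork enamine condensation of an electron-poor ketone; the C2-symmetric amine gives one enamine in which a methyl group sits over one face of the nucleophilic carbon.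

**Step 2**
Reactants: 3 (2R,5R)-1-(2,2-dimethyl-4H-1,3-dioxin-5-yl)-2,5-dimethylpyrrolidine; 4 acryloyl chloride
Product: 6 (1S,5R)-3,3-dimethyl-2,4-dioxabicyclo[3.3.1]nonane-6,9-dione, via bicyclic iminium chloride 5 (not isolated)
Conditions: 4 (1.05 equiv), toluene, −20 °C → 80 °C; then AcOH/H2O/THF, rt
Reagents that add atoms: water O
Why: Acryloyl chloride N-acylates the enamine and the N-acryloyl enammonium undergoes a [3,3]-sigmatropic shift (net Michael-type C-alkylation) that joins the enamine β-carbon to the acrylate β-carbon and leaves a ketene tethered to an iminium; loss of the α′ proton regenerates the enamine on the other side, the ketene C-acylates it, and hydrolysis of iminium 5 should give the diketone. The closest known reaction is the Stork-type α,α′-annulation of cyclic ketone enamines with acryloyl chloride to bicyclo[3.3.1]nonane-2,9-diones, with the α,α′-annulation of ketone enamines by 2-(bromomethyl)acrylates as a near relative. The carbocycle closes in the second bond-forming event by 6-(enolendo)-exo-dig attack of the enamine carbon on the ketene carbon, which requires both new bonds to be axial on the dioxane ring. C1 is controlled by the auxiliary: one methyl group of the (2R,5R)-pyrrolidine covers one face of the enamine β-carbon, so the C–C bond should form on the other face, which corresponds to the (1S) configuration; C5 is not an independent choice because the bridge can only span the two α-carbons cis. The step needs C- over O-acylation, a single annulation and a configurationally stable product: the N-acylation/rearrangement path secures the first, the single remaining α′ position the second, and the bridgehead position of both α-hydrogens (no enolisation of the 1,3-diketone) the third.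

**Step 3**
Reactants: 6 (1S,5R)-3,3-dimethyl-2,4-dioxabicyclo[3.3.1]nonane-6,9-dione
Product: 7 (1S,5R)-6-[(tert-butyldimethylsilyl)oxy]-3,3-dimethyl-2,4-dioxabicyclo[3.3.1]non-6-en-9-one
Conditions: TBSOTf (1.2 equiv), Et3N (2 equiv), CH2Cl2, 0 °C
Reagents that add atoms: tert-butyldimethylsilyl triflate CC(C)(C)[Si](C)(C)OS(=O)(=O)C(F)(F)F
Why: Silyl enol ether formation by soft enolisation; C7 is the only enolisable position (C1 and C5 are bridgeheads), so the C6 ketone is masked while the C9 ketone stays free.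

**Step 4**
Reactants: 7 (1S,5R)-6-[(tert-butyldimethylsilyl)oxy]-3,3-dimethyl-2,4-dioxabicyclo[3.3.1]non-6-en-9-one; 8 isopropyltriphenylphosphonium iodide
Product: 9 tert-butyl{[(1S,5S)-3,3-dimethyl-9-(propan-2-ylidene)-2,4-dioxabicyclo[3.3.1]non-6-en-6-yl]oxy}dimethylsilane
Conditions: 8 (2.0 equiv), nBuLi (1.9 equiv), THF, 0 °C; then 7, 0 → 60 °C
Reagents that add atoms: none
Why: Wittig olefination of a non-enolisable, doubly α-oxygenated and therefore electrophilic bridging ketone by the unstabilised ylide; the silyl enol ether is inert and no stereocentre is formed.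

**Step 5**
Reactants: 9 tert-butyl{[(1S,5S)-3,3-dimethyl-9-(propan-2-ylidene)-2,4-dioxabicyclo[3.3.1]non-6-en-6-yl]oxy}dimethylsilane
Product: 10 (2S,4S)-2,4-dihydroxy-3-(propan-2-ylidene)cyclohexan-1-one
Conditions: AcOH/THF/H2O (3:1:1), rt → 40 °C
Reagents that add atoms: none
Why: Mild acid hydrolysis of the strained bicyclic acetonide and of the silyl enol ether; weak acid is chosen to avoid allylic ionisation, and A(1,3) strain keeps the C2–H near the carbonyl plane, which should slow the enolisation that would move the double bond into conjugation.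

**Step 6**
Reactants: 10 (2S,4S)-2,4-dihydroxy-3-(propan-2-ylidene)cyclohexan-1-one
Product: 12 (2S,4S)-2-[(tert-butyldimethylsilyl)oxy]-3-(propan-2-ylidene)-4-[(triethylsilyl)oxy]cyclohexan-1-one, via mono-triethylsilyl ether 11 (not isolated)
Conditions: Et3SiCl (1.05 equiv), imidazole, CH2Cl2, −40 → −20 °C; then TBSOTf (1.3 equiv), 2,6-lutidine, −20 → 0 °C
Reagents that add atoms: chlorotriethylsilane CC[Si](Cl)(CC)CC; tert-butyldimethylsilyl triflate CC(C)(C)[Si](C)(C)OS(=O)(=O)C(F)(F)F
Why: Regioselective O-silylation; the C4 hydroxyl is an ordinary secondary alcohol, whereas the C2 hydroxyl is an α-ketol hydroxyl deactivated inductively and by hydrogen bonding to the carbonyl, so it should be capped second by the more reactive triflate.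

**Step 7**
Reactants: 12 (2S,4S)-2-[(tert-butyldimethylsilyl)oxy]-3-(propan-2-ylidene)-4-[(triethylsilyl)oxy]cyclohexan-1-one
Product: 13 (2S,3S,4S)-2-[(tert-butyldimethylsilyl)oxy]-3-(propan-2-yl)-4-[(triethylsilyl)oxy]cyclohexan-1-one
Conditions: H2 (50 bar), [Ir(cod)(PCy3)(py)]PF6 (5 mol %), CH2Cl2, rt
Reagents that add atoms: none
Why: Homogeneous hydrogenation of a tetrasubstituted alkene; A(1,3) strain with the isopropylidene methyl groups holds both silyloxy groups pseudoaxial on one face, so hydrogen should add from the other face and place the C3 isopropyl group cis to both oxygens.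

**Step 8**
Reactants: 13 (2S,3S,4S)-2-[(tert-butyldimethylsilyl)oxy]-3-(propan-2-yl)-4-[(triethylsilyl)oxy]cyclohexan-1-one
Product: 15 (4S,5S,6S)-6-[(tert-butyldimethylsilyl)oxy]-5-(propan-2-yl)-4-[(triethylsilyl)oxy]cyclohex-2-en-1-one, via trimethylsilyl enol ether 14 (not isolated)
Conditions: LiN(SiMe3)2 (1.2 equiv), Me3SiCl (1.5 equiv), THF, −78 °C; then Pd(OAc)2 (1.1 equiv), MeCN, rt
Reagents that add atoms: none
Why: Kinetic enolisation at the α-methylene (the other α-carbon is a hindered, oxygenated methine) followed by Saegusa–Ito dehydrosilylation with divalent palladium should introduce the enone double bond without touching the three stereocentres.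

**Step 9**
Reactants: 15 (4S,5S,6S)-6-[(tert-butyldimethylsilyl)oxy]-5-(propan-2-yl)-4-[(triethylsilyl)oxy]cyclohex-2-en-1-one
Product: 16 (4S,5S,6S)-6-[(tert-butyldimethylsilyl)oxy]-4-hydroxy-5-(propan-2-yl)cyclohex-2-en-1-one
Conditions: PPTS (0.2 equiv), MeOH, 0 °C → rt
Reagents that add atoms: none
Why: Acid-catalysed methanolysis cleaves a triethylsilyl ether far faster than a hindered tert-butyldimethylsilyl ether next to a carbonyl group.

**Step 10**
Reactants: 16 (4S,5S,6S)-6-[(tert-butyldimethylsilyl)oxy]-4-hydroxy-5-(propan-2-yl)cyclohex-2-en-1-one; 17 angelic acid, (2Z)-2-methylbut-2-enoic acid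
Product: 18 (1S,5S,6S)-5-[(tert-butyldimethylsilyl)oxy]-4-oxo-6-(propan-2-yl)cyclohex-2-en-1-yl (2Z)-2-methylbut-2-enoate
Conditions: 17, 2,4,6-trichlorobenzoyl chloride, Et3N, toluene, rt, filtered from the ammonium salt; then 16, toluene, 75 °C
Reagents that add atoms: none
Why: Yamaguchi esterification through the mixed anhydride, run without DMAP and without free amine to avoid Z to E isomerisation of the angelate and 1,3-silyl migration.

**Step 11**
Reactants: 18 (1S,5S,6S)-5-[(tert-butyldimethylsilyl)oxy]-4-oxo-6-(propan-2-yl)cyclohex-2-en-1-yl (2Z)-2-methylbut-2-enoate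
Product: 19 (1S,5S,6R)-5-hydroxy-4-oxo-6-(propan-2-yl)cyclohex-2-en-1-yl (2Z)-2-methylbut-2-enoate
Conditions: HF·pyridine, THF/pyridine, 0 °C → rt
Reagents that add atoms: none
Why: Buffered fluoride desilylation frees the α-ketol under mildly acidic conditions that should disfavour 1,3-acyl migration and epimerisation (the descriptor at C6 changes only through CIP priorities).

**Step 12**
Reactants: 20 (tert-butyldimethylsilyloxy)acetaldehyde; 21 ethyl 2-(triphenylphosphoranylidene)propanoate
Product: 22 ethyl (2E)-4-[(tert-butyldimethylsilyl)oxy]-2-methylbut-2-enoate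
Conditions: CH2Cl2, rt
Reagents that add atoms: none
Why: Wittig olefination with a stabilised α-methyl ylide, which should give the E trisubstituted enoate.

**Step 13**
Reactants: 22 ethyl (2E)-4-[(tert-butyldimethylsilyl)oxy]-2-methylbut-2-enoate
Product: 23 (2E)-4-[(tert-butyldimethylsilyl)oxy]-2-methylbut-2-enoic acid
Conditions: LiOH·H2O, THF/MeOH/H2O, rt; then 1 M HCl to pH 4, 0 °C
Reagents that add atoms: lithium hydroxide [Li+].[OH-]
Why: Saponification of the ethyl ester; the primary silyl ether tolerates aqueous base at room temperature.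

**Step 14**
Reactants: 19 (1S,5S,6R)-5-hydroxy-4-oxo-6-(propan-2-yl)cyclohex-2-en-1-yl (2Z)-2-methylbut-2-enoate; 23 (2E)-4-[(tert-butyldimethylsilyl)oxy]-2-methylbut-2-enoic acid
Product: 24 (1S,5S,6S)-5-{[(2E)-4-[(tert-butyldimethylsilyl)oxy]-2-methylbut-2-enoyl]oxy}-4-oxo-6-(propan-2-yl)cyclohex-2-en-1-yl (2Z)-2-methylbut-2-enoate
Conditions: EDC·HCl (1.5 equiv), DMAP (0.2 equiv), CH2Cl2, 0 °C → rt
Reagents that add atoms: none
Why: Steglich esterification of the α-ketol hydroxyl at low temperature, where acylation should outrun migration of the hindered angelate.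

**Step 15**
Reactants: 24 (1S,5S,6S)-5-{[(2E)-4-[(tert-butyldimethylsilyl)oxy]-2-methylbut-2-enoyl]oxy}-4-oxo-6-(propan-2-yl)cyclohex-2-en-1-yl (2Z)-2-methylbut-2-enoate
Product: 25 (1S,5S,6S)-5-{[(2E)-4-[(tert-butyldimethylsilyl)oxy]-2-methylbut-2-enoyl]oxy}-3-(hydroxymethyl)-4-oxo-6-(propan-2-yl)cyclohex-2-en-1-yl (2Z)-2-methylbut-2-enoate
Conditions: 37% aq. HCHO, DMAP (0.3 equiv), THF, rt
Reagents that add atoms: formaldehyde C=O
Why: Morita–Baylis–Hillman hydroxymethylation of a cyclohexenone at its α-carbon, the only position activated by reversible amine addition to the β-carbon; the trisubstituted enoate esters are not acceptors under these conditions.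

**Step 16**
Reactants: 25 (1S,5S,6S)-5-{[(2E)-4-[(tert-butyldimethylsilyl)oxy]-2-methylbut-2-enoyl]oxy}-3-(hydroxymethyl)-4-oxo-6-(propan-2-yl)cyclohex-2-en-1-yl (2Z)-2-methylbut-2-enoate
Product: 26 (1S,5S,6S)-3-(hydroxymethyl)-5-{[(2E)-4-hydroxy-2-methylbut-2-enoyl]oxy}-4-oxo-6-(propan-2-yl)cyclohex-2-en-1-yl (2Z)-2-methylbut-2-enoate
Conditions: HF·pyridine, THF/pyridine, 0 °C
Reagents that add atoms: none
Why: Fluoride desilylation of the primary allylic silyl ether under buffered acidic conditions, which should leave both esters and the enone untouched.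

**Compound list**
1 | 2,2-dimethyl-1,3-dioxan-5-one | CC1(C)OCC(=O)CO1 | starting material
2 | (2R,5R)-2,5-dimethylpyrrolidine | C[C@@H]1CC[C@@H](C)N1 | starting material
3 | (2R,5R)-1-(2,2-dimethyl-4H-1,3-dioxin-5-yl)-2,5-dimethylpyrrolidine | CC1(C)OCC(=CO1)N1[C@H](C)CC[C@H]1C | intermediate
4 | acryloyl chloride | C=CC(Cl)=O | starting material
5 | (2R,5R)-1-[(1S,5S)-3,3-dimethyl-6-oxo-2,4-dioxabicyclo[3.3.1]nonan-9-ylidene]-2,5-dimethylpyrrolidin-1-ium chloride | CC1(C)O[C@H]2CCC(=O)[C@@H](O1)C2=[N+]1[C@H](C)CC[C@H]1C.[Cl-] | intermediate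
6 | (1S,5R)-3,3-dimethyl-2,4-dioxabicyclo[3.3.1]nonane-6,9-dione | CC1(C)O[C@H]2CCC(=O)[C@@H](O1)C2=O | intermediate
7 | (1S,5R)-6-[(tert-butyldimethylsilyl)oxy]-3,3-dimethyl-2,4-dioxabicyclo[3.3.1]non-6-en-9-one | CC1(C)O[C@H]2CC=C(O[Si](C)(C)C(C)(C)C)[C@@H](O1)C2=O | intermediate
8 | isopropyltriphenylphosphonium iodide | CC(C)[P+](c1ccccc1)(c1ccccc1)c1ccccc1.[I-] | starting material
9 | tert-butyl{[(1S,5S)-3,3-dimethyl-9-(propan-2-ylidene)-2,4-dioxabicyclo[3.3.1]non-6-en-6-yl]oxy}dimethylsilane | CC1(C)O[C@H]2CC=C(O[Si](C)(C)C(C)(C)C)[C@@H](O1)C2=C(C)C | intermediate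
10 | (2S,4S)-2,4-dihydroxy-3-(propan-2-ylidene)cyclohexan-1-one | O[C@H]1CCC(=O)[C@@H](O)C1=C(C)C | intermediate
11 | (2S,4S)-2-hydroxy-3-(propan-2-ylidene)-4-[(triethylsilyl)oxy]cyclohexan-1-one | CC[Si](CC)(CC)O[C@H]1CCC(=O)[C@@H](O)C1=C(C)C | intermediate
12 | (2S,4S)-2-[(tert-butyldimethylsilyl)oxy]-3-(propan-2-ylidene)-4-[(triethylsilyl)oxy]cyclohexan-1-one | CC[Si](CC)(CC)O[C@H]1CCC(=O)[C@@H](O[Si](C)(C)C(C)(C)C)C1=C(C)C | intermediate
13 | (2S,3S,4S)-2-[(tert-butyldimethylsilyl)oxy]-3-(propan-2-yl)-4-[(triethylsilyl)oxy]cyclohexan-1-one | CC[Si](CC)(CC)O[C@H]1CCC(=O)[C@@H](O[Si](C)(C)C(C)(C)C)[C@H]1C(C)C | intermediate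
14 | {[(4S,5S,6S)-6-[(tert-butyldimethylsilyl)oxy]-5-(propan-2-yl)-4-[(triethylsilyl)oxy]cyclohex-1-en-1-yl]oxy}trimethylsilane | CC[Si](CC)(CC)O[C@H]1CC=C(O[Si](C)(C)C)[C@@H](O[Si](C)(C)C(C)(C)C)[C@H]1C(C)C | intermediate
15 | (4S,5S,6S)-6-[(tert-butyldimethylsilyl)oxy]-5-(propan-2-yl)-4-[(triethylsilyl)oxy]cyclohex-2-en-1-one | CC[Si](CC)(CC)O[C@H]1C=CC(=O)[C@@H](O[Si](C)(C)C(C)(C)C)[C@H]1C(C)C | intermediate
16 | (4S,5S,6S)-6-[(tert-butyldimethylsilyl)oxy]-4-hydroxy-5-(propan-2-yl)cyclohex-2-en-1-one | O[C@H]1C=CC(=O)[C@@H](O[Si](C)(C)C(C)(C)C)[C@H]1C(C)C | intermediate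
17 | angelic acid, (2Z)-2-methylbut-2-enoic acid | C/C=C(/C)C(=O)O | starting material
18 | (1S,5S,6S)-5-[(tert-butyldimethylsilyl)oxy]-4-oxo-6-(propan-2-yl)cyclohex-2-en-1-yl (2Z)-2-methylbut-2-enoate | C/C=C(/C)C(=O)O[C@H]1C=CC(=O)[C@@H](O[Si](C)(C)C(C)(C)C)[C@H]1C(C)C | intermediate
19 | (1S,5S,6R)-5-hydroxy-4-oxo-6-(propan-2-yl)cyclohex-2-en-1-yl (2Z)-2-methylbut-2-enoate | C/C=C(/C)C(=O)O[C@H]1C=CC(=O)[C@@H](O)[C@H]1C(C)C | intermediate
20 | (tert-butyldimethylsilyloxy)acetaldehyde | CC(C)(C)[Si](C)(C)OCC=O | starting material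
21 | ethyl 2-(triphenylphosphoranylidene)propanoate | CCOC(=O)C(C)=P(c1ccccc1)(c1ccccc1)c1ccccc1 | starting material
22 | ethyl (2E)-4-[(tert-butyldimethylsilyl)oxy]-2-methylbut-2-enoate | CCOC(=O)/C(C)=C/CO[Si](C)(C)C(C)(C)C | intermediate
23 | (2E)-4-[(tert-butyldimethylsilyl)oxy]-2-methylbut-2-enoic acid | OC(=O)/C(C)=C/CO[Si](C)(C)C(C)(C)C | intermediate
24 | (1S,5S,6S)-5-{[(2E)-4-[(tert-butyldimethylsilyl)oxy]-2-methylbut-2-enoyl]oxy}-4-oxo-6-(propan-2-yl)cyclohex-2-en-1-yl (2Z)-2-methylbut-2-enoate | C/C=C(/C)C(=O)O[C@H]1C=CC(=O)[C@@H](OC(=O)/C(C)=C/CO[Si](C)(C)C(C)(C)C)[C@H]1C(C)C | intermediate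
25 | (1S,5S,6S)-5-{[(2E)-4-[(tert-butyldimethylsilyl)oxy]-2-methylbut-2-enoyl]oxy}-3-(hydroxymethyl)-4-oxo-6-(propan-2-yl)cyclohex-2-en-1-yl (2Z)-2-methylbut-2-enoate | C/C=C(/C)C(=O)O[C@H]1C=C(CO)C(=O)[C@@H](OC(=O)/C(C)=C/CO[Si](C)(C)C(C)(C)C)[C@H]1C(C)C | intermediate
26 | (1S,5S,6S)-3-(hydroxymethyl)-5-{[(2E)-4-hydroxy-2-methylbut-2-enoyl]oxy}-4-oxo-6-(propan-2-yl)cyclohex-2-en-1-yl (2Z)-2-methylbut-2-enoate | C/C=C(/C)C(=O)O[C@H]1C=C(CO)C(=O)[C@@H](OC(=O)/C(C)=C/CO)[C@H]1C(C)C | target

**Step count**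
Total steps: 16. Longest linear sequence: 14 (steps 1–11 and 14–16; steps 12–13 make the side-chain acid).

**Steps most likely to fail**

1. Step 2. The auxiliary may discriminate poorly between the two faces of the enamine carbon in the first C–C bond formation, or may favour the opposite face to the one the steric model predicts. Fallback: from 1, condense with pyrrolidine to the achiral enamine 1-(2,2-dimethyl-4H-1,3-dioxin-5-yl)pyrrolidine F1, run the same annulation with 4 to give racemic 3,3-dimethyl-2,4-dioxabicyclo[3.3.1]nonane-6,9-dione F2, and separate the enantiomers by preparative chromatography on a chiral stationary phase. The (1S,5R) enantiomer is 6, where the route is rejoined.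

2. Step 7. The hindered tetrasubstituted alkene may reduce slowly, the β,γ-double bond may migrate into conjugation with the ketone, or facial control may be incomplete. Fallback: from 12, move the double bond into conjugation on purpose (DBU, CH2Cl2) to give (4S)-2-[(tert-butyldimethylsilyl)oxy]-3-(propan-2-yl)-4-[(triethylsilyl)oxy]cyclohex-2-en-1-one F3. Then hydrogenate the endocyclic enone (H2, Pd/C, EtOAc). Cis addition on the face anti to the pseudoaxial C4 silyloxy group should set C2 and C3 together and arrive at 13.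

3. Step 15. Under the nucleophilic amine and aqueous conditions, an ester may be cleaved, an acyl group may migrate to the new primary hydroxyl, or the α-acyloxy ketone carbon may epimerise. Fallback: from 24, α-iodinate the enone (I2, pyridine, CH2Cl2) to (1R,5S,6S)-5-{[(2E)-4-[(tert-butyldimethylsilyl)oxy]-2-methylbut-2-enoyl]oxy}-3-iodo-4-oxo-6-(propan-2-yl)cyclohex-2-en-1-yl (2Z)-2-methylbut-2-enoate F4 (same spatial arrangement as 24; the C1 descriptor changes through CIP priorities). Then couple with (tributylstannyl)methanol (Pd(PPh3)4, dioxane, 80 °C; Stille coupling) to arrive at 25.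

**Further compounds**
F1 | step 2 | 1-(2,2-dimethyl-4H-1,3-dioxin-5-yl)pyrrolidine | CC1(C)OCC(=CO1)N1CCCC1
F2 | step 2 | racemic 3,3-dimethyl-2,4-dioxabicyclo[3.3.1]nonane-6,9-dione | CC1(C)OC2CCC(=O)C(O1)C2=O
F3 | step 7 | (4S)-2-[(tert-butyldimethylsilyl)oxy]-3-(propan-2-yl)-4-[(triethylsilyl)oxy]cyclohex-2-en-1-one | CC[Si](CC)(CC)O[C@H]1CCC(=O)C(O[Si](C)(C)C(C)(C)C)=C1C(C)C
F4 | step 15 | (1R,5S,6S)-5-{[(2E)-4-[(tert-butyldimethylsilyl)oxy]-2-methylbut-2-enoyl]oxy}-3-iodo-4-oxo-6-(propan-2-yl)cyclohex-2-en-1-yl (2Z)-2-methylbut-2-enoate | C/C=C(/C)C(=O)O[C@H]1C=C(I)C(=O)[C@@H](OC(=O)/C(C)=C/CO[Si](C)(C)C(C)(C)C)[C@H]1C(C)C
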